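**Retrosynthetic overview**
1. Target 19 comes from bis-MOM ether 18 by a final mild acid deprotection; both Z alkenes come from the skipped 8,11-diyne 17 by syn semi-hydrogenation.
2. Diyne 17 is cut at C10–C11: copper-mediated coupling of propargylic bromide 9 (arene plus C1–C10) with terminal alkyne 14 (C11–C17).
3. Bromide 9 comes from an aryl Grignard reagent plus 1,7-dibromoheptane (aryl–C1 bond), then propargyl alcohol dianion (C7–C8 bond), then OH to Br.
4. Alkyne 14 comes from (S)-propylene oxide, the source of the only stereocentre (C16, S), plus a TMS-capped but-3-ynyl Grignard reagent, then desilylation.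
5. No ring is formed: the resorcinol ring is bought as 5-bromoresorcinol and carried as its bis-MOM ether.

Assumption: compounds 1, 3, 6, 10 and 11 are taken as commercial; carbon building blocks are numbered as reactants, and only unnumbered reagents are entered under "Reagents that add atoms".

**Route**

Step 1
Reactants: 1 5-bromobenzene-1,3-diol (5-bromoresorcinol)
Product: 2 1-bromo-3,5-bis(methoxymethoxy)benzene
Conditions: NaH (2.4 equiv), DMF, 0 °C; MOMCl (2.4 equiv), 0 °C → rt
Reagents that add atoms: chloromethyl methyl ether (MOMCl), COCCl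
Why: Williamson-type O-alkylation of both phenoxides gives the bis-MOM ether, which withstands Grignard, organolithium and carbonate conditions and is later removed by mild acid that spares a skipped diene.

Step 2
Reactants: 2 1-bromo-3,5-bis(methoxymethoxy)benzene; 3 1,7-dibromoheptane
Product: 5 1-(7-bromoheptyl)-3,5-bis(methoxymethoxy)benzene, via arylmagnesium bromide 4 (not isolated)
Conditions: Mg, THF, reflux; then 3 (3 equiv), Li2CuCl4 (3 mol%), THF, 0 °C → rt
Reagents that add atoms: none
Why: Kochi-type copper-catalysed sp2–sp3 cross-coupling of the aryl Grignard reagent with a primary alkyl bromide, the threefold excess of dibromide holding the reaction at monoarylation.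

Step 3
Reactants: 5 1-(7-bromoheptyl)-3,5-bis(methoxymethoxy)benzene; 6 prop-2-yn-1-ol
Product: 8 10-[3,5-bis(methoxymethoxy)phenyl]dec-2-yn-1-ol, via dilithiated propargyl alcohol 7 (not isolated)
Conditions: 6 (2 equiv), n-BuLi (3.9 equiv), THF/HMPA, −78 → 0 °C; then 5, 0 °C → rt; H2O
Reagents that add atoms: none
Why: SN2 acetylide alkylation, in which the C-lithio end of the O,C-dianion is far more nucleophilic than the alkoxide, so the primary bromide is displaced at carbon only.

Step 4
Reactants: 8 10-[3,5-bis(methoxymethoxy)phenyl]dec-2-yn-1-ol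
Product: 9 1-(10-bromodec-8-yn-1-yl)-3,5-bis(methoxymethoxy)benzene
Conditions: CBr4, PPh3, CH2Cl2, 0 °C
Reagents that add atoms: carbon tetrabromide, BrC(Br)(Br)Br
Why: The Appel reaction converts the primary propargylic alcohol into the bromide under near-neutral conditions that leave the MOM ethers and the alkyne alone.

Step 5
Reactants: 10 (4-bromobut-1-yn-1-yl)trimethylsilane; 11 (S)-2-methyloxirane ((S)-propylene oxide)
Product: 13 (2S)-7-(trimethylsilyl)hept-6-yn-2-ol, via homopropargylic Grignard reagent 12 (not isolated)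
Conditions: Mg, THF, 40 °C; then CuI (10 mol%), 11, THF, −30 → 0 °C; H2O
Reagents that add atoms: none
Why: Copper-catalysed Grignard opening of the epoxide (SN2) at its unhindered CH2 terminus never breaks the C–O bond at the stereocentre, so the S configuration of 11 becomes the S carbinol that is C16 of the target.

Step 6
Reactants: 13 (2S)-7-(trimethylsilyl)hept-6-yn-2-ol
Product: 14 (2S)-hept-6-yn-2-ol
Conditions: K2CO3 (0.2 equiv), MeOH, rt
Reagents that add atoms: none
Why: Methoxide-mediated protodesilylation of the alkynyl–silicon bond frees the terminal alkyne without touching the carbinol stereocentre.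

Step 7
Reactants: 9 1-(10-bromodec-8-yn-1-yl)-3,5-bis(methoxymethoxy)benzene; 14 (2S)-hept-6-yn-2-ol
Product: 17 (2S)-17-[3,5-bis(methoxymethoxy)phenyl]heptadeca-6,9-diyn-2-ol, via propargylic iodide 15 (not isolated), via copper acetylide 16 (not isolated)
Conditions: CuI (1 equiv), NaI (1 equiv), Cs2CO3 (1 equiv), DMF, rt, Ar
Reagents that add atoms: none
Why: Copper-mediated sp–sp3 coupling (Finkelstein exchange to the iodide, then substitution by the monovalent copper acetylide) builds the skipped diyne under carbonate conditions too mild to isomerise it to an allene and tolerant of the free secondary alcohol.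

Step 8
Reactants: 17 (2S)-17-[3,5-bis(methoxymethoxy)phenyl]heptadeca-6,9-diyn-2-ol
Product: 18 (2S,6Z,9Z)-17-[3,5-bis(methoxymethoxy)phenyl]heptadeca-6,9-dien-2-ol
Conditions: H2 (1 atm), Lindlar catalyst (5% Pd on CaCO3, poisoned with Pb(OAc)2), quinoline, EtOAc, rt, stopped after 2 equiv H2
Reagents that add atoms: none
Why: Lindlar semi-hydrogenation delivers H2 syn to each alkyne on the poisoned palladium surface, setting both Z alkenes while the MOM ethers, the arene and the carbinol are untouched.

Step 9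
Reactants: 18 (2S,6Z,9Z)-17-[3,5-bis(methoxymethoxy)phenyl]heptadeca-6,9-dien-2-ol
Product: 19 Hansfordiol D (5-[(8Z,11Z,16S)-16-hydroxyheptadeca-8,11-dien-1-yl]benzene-1,3-diol)
Conditions: HCl (2 M), MeOH, rt → 40 °C, N2
Reagents that add atoms: none
Why: Acid-catalysed acetal exchange to dimethoxymethane removes both aryl MOM ethers under conditions in which the isolated Z,Z-skipped diene and the secondary alcohol are stable.

**Compound list**
1 | 5-bromobenzene-1,3-diol (5-bromoresorcinol) | Oc1cc(O)cc(Br)c1 | starting material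
2 | 1-bromo-3,5-bis(methoxymethoxy)benzene | COCOc1cc(Br)cc(OCOC)c1 | intermediate
3 | 1,7-dibromoheptane | BrCCCCCCCBr | starting material
4 | [3,5-bis(methoxymethoxy)phenyl]magnesium bromide | COCOc1cc([Mg]Br)cc(OCOC)c1 | intermediate
5 | 1-(7-bromoheptyl)-3,5-bis(methoxymethoxy)benzene | COCOc1cc(CCCCCCCBr)cc(OCOC)c1 | intermediate
6 | prop-2-yn-1-ol (propargyl alcohol) | C#CCO | starting material
7 | dilithium salt of prop-2-yn-1-ol (O,C-dianion) | [Li]C#CCO[Li] | intermediate
8 | 10-[3,5-bis(methoxymethoxy)phenyl]dec-2-yn-1-ol | COCOc1cc(CCCCCCCC#CCO)cc(OCOC)c1 | intermediate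
9 | 1-(10-bromodec-8-yn-1-yl)-3,5-bis(methoxymethoxy)benzene | COCOc1cc(CCCCCCCC#CCBr)cc(OCOC)c1 | intermediate
10 | (4-bromobut-1-yn-1-yl)trimethylsilane | C[Si](C)(C)C#CCCBr | starting material
11 | (S)-2-methyloxirane ((S)-propylene oxide) | C[C@H]1CO1 | starting material
12 | [4-(trimethylsilyl)but-3-yn-1-yl]magnesium bromide | C[Si](C)(C)C#CCC[Mg]Br | intermediate
13 | (2S)-7-(trimethylsilyl)hept-6-yn-2-ol | C[C@H](O)CCCC#C[Si](C)(C)C | intermediate
14 | (2S)-hept-6-yn-2-ol | C[C@H](O)CCCC#C | intermediate
15 | 1-(10-iododec-8-yn-1-yl)-3,5-bis(methoxymethoxy)benzene | COCOc1cc(CCCCCCCC#CCI)cc(OCOC)c1 | intermediate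
16 | [(6S)-6-hydroxyhept-1-yn-1-yl]copper (copper acetylide of 14) | C[C@H](O)CCCC#C[Cu] | intermediate
17 | (2S)-17-[3,5-bis(methoxymethoxy)phenyl]heptadeca-6,9-diyn-2-ol | C[C@H](O)CCCC#CCC#CCCCCCCCc1cc(OCOC)cc(OCOC)c1 | intermediate
18 | (2S,6Z,9Z)-17-[3,5-bis(methoxymethoxy)phenyl]heptadeca-6,9-dien-2-ol | C[C@H](O)CCC/C=C\C/C=C\CCCCCCCc1cc(OCOC)cc(OCOC)c1 | intermediate
19 | Hansfordiol D, 5-[(8Z,11Z,16S)-16-hydroxyheptadeca-8,11-dien-1-yl]benzene-1,3-diol | C[C@H](O)CCC/C=C\C/C=C\CCCCCCCc1cc(O)cc(O)c1 | target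

**Totals**
Total step count: 9.
Longest linear sequence: 7 steps (1, 2, 3, 4, 7, 8, 9, from compound 1); the branch to 14 is 2 steps (5, 6).

**Three steps most likely to fail, with fallbacks**

Step 8 (semi-hydrogenation of the skipped diyne). The risk is over-reduction or incomplete reduction, giving mixtures that are hard to separate from 18. The fallback sets out from 14 and 5 and comes back at 18, so steps 3, 4, 7 and 8 are not needed. It makes the C8=C9 alkene by a Z-selective Wittig reaction and the C11=C12 alkene by semi-hydrogenation of one isolated alkyne, so no skipped diyne is ever reduced. Compound 14 is deprotonated twice (n-BuLi, 2 equiv, THF/HMPA) to the dilithium salt F5, which opens ethylene oxide (C1CO1) to give (8S)-non-3-yne-1,8-diol F6. Semi-hydrogenation (H2, Pd on CaCO3 poisoned with Pb(OAc)2, quinoline) gives (3Z,8S)-non-3-ene-1,8-diol F7. I2, PPh3 and imidazole (1.05 equiv, CH2Cl2, 0 °C) iodinate the primary alcohol selectively to give (2S,6Z)-9-iodonon-6-en-2-ol F8, and PPh3 in MeCN at reflux gives [(3Z,8S)-8-hydroxynon-3-en-1-yl]triphenylphosphonium iodide F9. In parallel, 5 is converted (Mg, THF) into the alkylmagnesium bromide F10, which is formylated with DMF to give 8-[3,5-bis(methoxymethoxy)phenyl]octanal F11. F9 with NaN(SiMe3)2 (2.1 equiv, THF, −78 °C) gives the sodium alkoxide ylide F12, which reacts with F11 to give 18.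

Step 3 (alkylation of the propargyl alcohol dianion). The risk is low conversion from the poorly soluble dianion, or E2 and O-alkylation side reactions. The fallback sets out from 5 and comes back at 8, adding the three carbons in two stages. Compound 5 is ethynylated with LiC≡CH·H2NCH2CH2NH2 in DMSO at rt to give 1-(non-8-yn-1-yl)-3,5-bis(methoxymethoxy)benzene F3. n-BuLi in THF at −78 °C gives the lithium acetylide F4, which is hydroxymethylated with paraformaldehyde to give 8.

Step 2 (copper-catalysed aryl Grignard coupling with a dibromide). The risk is double arylation, biaryl homocoupling or sluggish coupling of the aryl Grignard reagent. The fallback sets out from 2 and comes back at 5, replacing the sp2–sp3 coupling by sp2–sp coupling and saturation. Compound 2 and hept-6-yn-1-ol (C#CCCCCCO) undergo Sonogashira coupling (PdCl2(PPh3)2, CuI, Et3N, 70 °C) to give 7-[3,5-bis(methoxymethoxy)phenyl]hept-6-yn-1-ol F1. Full hydrogenation (H2, Pd/C, EtOAc) gives 7-[3,5-bis(methoxymethoxy)phenyl]heptan-1-ol F2, and Appel bromination (CBr4, PPh3, CH2Cl2, 0 °C) gives 5.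

**Further compounds**
F1 | step 2 | 7-[3,5-bis(methoxymethoxy)phenyl]hept-6-yn-1-ol | COCOc1cc(C#CCCCCCO)cc(OCOC)c1
F2 | step 2 | 7-[3,5-bis(methoxymethoxy)phenyl]heptan-1-ol | COCOc1cc(CCCCCCCO)cc(OCOC)c1
F3 | step 3 | 1-(non-8-yn-1-yl)-3,5-bis(methoxymethoxy)benzene | COCOc1cc(CCCCCCCC#C)cc(OCOC)c1
F4 | step 3 | lithium acetylide of F3, {9-[3,5-bis(methoxymethoxy)phenyl]non-1-yn-1-yl}lithium | COCOc1cc(CCCCCCCC#C[Li])cc(OCOC)c1
F5 | step 8 | dilithium salt of (2S)-hept-6-yn-2-ol (O,C-dianion of 14) | C[C@H](O[Li])CCCC#C[Li]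
F6 | step 8 | (8S)-non-3-yne-1,8-diol | C[C@H](O)CCCC#CCCO
F7 | step 8 | (3Z,8S)-non-3-ene-1,8-diol | C[C@H](O)CCC/C=C\CCO
F8 | step 8 | (2S,6Z)-9-iodonon-6-en-2-ol | C[C@H](O)CCC/C=C\CCI
F9 | step 8 | [(3Z,8S)-8-hydroxynon-3-en-1-yl]triphenylphosphonium iodide | C[C@H](O)CCC/C=C\CC[P+](c1ccccc1)(c1ccccc1)c1ccccc1.[I-]
F10 | step 8 | {7-[3,5-bis(methoxymethoxy)phenyl]heptyl}magnesium bromide | COCOc1cc(CCCCCCC[Mg]Br)cc(OCOC)c1
F11 | step 8 | 8-[3,5-bis(methoxymethoxy)phenyl]octanal | COCOc1cc(CCCCCCCC=O)cc(OCOC)c1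
F12 | step 8 | sodium (2S,6Z)-9-(triphenylphosphoranylidene)non-6-en-2-olate (alkoxide ylide from F9) | C[C@H]([O-])CCC/C=C\CC=P(c1ccccc1)(c1ccccc1)c1ccccc1.[Na+]
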